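**Strategy**

Everything rests on opening the pyran ring of the 2H-chromene at C8a–O1 and C4a–C4. 3-Methylbut-2-enal supplies O1, the gem-dimethyl carbon C2, C3 and C4, while the neighbouring arene carbons C4a and C8a are the two ends of an aryne. In one fluoride-triggered operation aryne and enal combine by [2+2] addition, benzoxete opening and oxa-6π closure. This finishes the bicyclic core with the C8 prenyl group, the C7 methoxy group and the masked C5 oxygen already in place. The precursor is a pentasubstituted ortho-silyl aryl triflate built by two carbamate-directed metalations. The C6 acyl chain follows by lithiation between the two ether oxygens.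

Key step: step 7

Remark on stereochemistry: the target has no stereogenic element (no stereocentre; one ring cis-alkene and one alkene with two identical methyls), so it is a single achiral compound and no enantiocontrol is needed.

Remark on bond bookkeeping: the annulation makes three σ-bonds, C8a–O1, C4a–C4 and, in the electrocyclisation that actually closes the ring, O1–C2. The former carbonyl bond O1–C4 of the enal is broken.

Remark on the precursor: the MOM ether is kept at the future C5 oxygen because it does three jobs. It is the co-director for the silylation, the inductive control element of the aryne, and the director for the late C6 lithiation. The N,N-diethylcarbamate is chosen as the hub so that no silyl triflate or acid is needed while the MOM ether and the electron-rich aryl–silicon bond are present.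

**Route**

Step 1
Reactants: 1 5-methoxyresorcinol
Product: 2 3-methoxy-5-(methoxymethoxy)phenol
Conditions: MOMCl (1.0 equiv), i-Pr2NEt, CH2Cl2, 0 °C → rt; diol and bis-ether separated and recycled
Reagents that add atoms: chloromethyl methyl ether, COCCl
Why: Williamson-type O-alkylation of one of two equivalent phenols; with one equivalent of MOMCl the mono-ether should be the main product.

Step 2
Reactants: 2 3-methoxy-5-(methoxymethoxy)phenol
Product: 3 3-methoxy-5-(methoxymethoxy)phenyl N,N-diethylcarbamate
Conditions: Et2NCOCl, K2CO3, MeCN, 80 °C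
Reagents that add atoms: N,N-diethylcarbamoyl chloride, CCN(CC)C(Cl)=O
Why: O-acylation of the phenol with a carbamoyl chloride places the strongest ortho-directing group on the oxygen that later leaves as triflate.

Step 3
Reactants: 3 3-methoxy-5-(methoxymethoxy)phenyl N,N-diethylcarbamate
Product: 5 5-methoxy-3-(methoxymethoxy)-2-(trimethylsilyl)phenyl N,N-diethylcarbamate, via aryllithium 4 (not isolated)
Conditions: s-BuLi, TMEDA, THF, −78 °C; TMSCl, −78 °C → rt
Reagents that add atoms: chlorotrimethylsilane, C[Si](C)(C)Cl
Why: Directed ortho-metalation (Snieckus): the C–H between carbamate and MOM ether should be the most acidic, since both groups coordinate lithium and OMOM is a stronger co-director than OMe, and silylation at −78 °C precedes anionic ortho-Fries migration.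

Step 4
Reactants: 5 5-methoxy-3-(methoxymethoxy)-2-(trimethylsilyl)phenyl N,N-diethylcarbamate; 6 prenyl bromide
Product: 8 3-methoxy-5-(methoxymethoxy)-2-(3-methylbut-2-enyl)-6-(trimethylsilyl)phenyl N,N-diethylcarbamate, via aryllithium 7 (not isolated)
Conditions: s-BuLi, TMEDA, THF, −78 °C; CuBr·SMe2 (10 mol %), then 6, −78 → −20 °C
Reagents that add atoms: none
Why: Second directed ortho-metalation at the only carbamate-ortho C–H left (silicon blocks the other, and the carbamate outranks the OMe/OMOM pair), then copper-catalysed SN2 allylation of the aryllithium, which should give the linear prenyl isomer.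

Step 5
Reactants: 8 3-methoxy-5-(methoxymethoxy)-2-(3-methylbut-2-enyl)-6-(trimethylsilyl)phenyl N,N-diethylcarbamate
Product: 9 3-methoxy-5-(methoxymethoxy)-2-(3-methylbut-2-enyl)-6-(trimethylsilyl)phenol
Conditions: LiAlH4, THF, 0 → 60 °C; cold aq. Rochelle salt/NH4Cl work-up
Reagents that add atoms: none
Why: Hydride reduction of the aryl carbamate frees the phenol under aprotic, non-acidic conditions, so the acid-labile aryl–silicon bond, the MOM ether and the prenyl alkene should remain.

Step 6
Reactants: 9 3-methoxy-5-(methoxymethoxy)-2-(3-methylbut-2-enyl)-6-(trimethylsilyl)phenol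
Product: 10 3-methoxy-5-(methoxymethoxy)-2-(3-methylbut-2-enyl)-6-(trimethylsilyl)phenyl trifluoromethanesulfonate
Conditions: Tf2O, pyridine, CH2Cl2, −20 → 0 °C
Reagents that add atoms: trifluoromethanesulfonic anhydride, O=S(=O)(OS(=O)(=O)C(F)(F)F)C(F)(F)F
Why: O-triflation of the phenol is the standard last step to an ortho-silyl aryl triflate (Kobayashi aryne precursor), and the pyridine buffer avoids protodesilylation of the electron-rich ring.

Step 7
Reactants: 10 3-methoxy-5-(methoxymethoxy)-2-(3-methylbut-2-enyl)-6-(trimethylsilyl)phenyl trifluoromethanesulfonate; 11 3-methylbut-2-enal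
Product: 15 7-methoxy-5-(methoxymethoxy)-2,2-dimethyl-8-(3-methylbut-2-enyl)-2H-chromene, via aryne 12 (not isolated), via benzoxete 13 (not isolated), via ortho-quinone methide 14 (not isolated)
Conditions: CsF (3 equiv), 11 (5 equiv), MeCN, rt; 10 added slowly
Reagents that add atoms: none
Why: Fluoride attacks silicon and triflate leaves to give aryne 12; the C5 MOM ether polarises the strained bond inductively, so the aldehyde oxygen attacks the remote aryne carbon (future C8a) and the C4a carbanion, stabilised next to the C5 oxygen, closes onto the carbonyl carbon to give benzoxete 13 (formal [2+2]). Thermal 4π opening breaks the former carbonyl bond O1–C4 and gives ortho-quinone methide 14, whose Z isomer (vinyl group syn to the ring carbonyl) closes the six-membered pyran by thermal disrotatory oxa-6π electrocyclisation, forming O1–C2 at the gem-dimethyl carbon; the E isomer can only revert through 13. The closest known reaction type is the annulation of fluoride-generated arynes with α,β-unsaturated aldehydes to 2H-chromenes, related to aryne insertion into formamide C=O bonds. No stereocentre remains, because the sp3 carbon of 13 becomes the sp2 carbon C4. The selectivity needed is regiochemical (oxygen at C8a, carbon at C4a) and should be secured by the 3-alkoxy effect of the MOM ether; the prenyl group on the other flank is a weakly directing alkyl group of modest bulk towards a small oxygen nucleophile, and the C7 methoxy group lies too far away to matter much. Excess enal and slow release of the aryne should suppress ene reaction at prenyl groups and capture of 14 by a second aryne.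

Step 8
Reactants: 16 4-hydroxyphenylacetic acid
Product: 17 2-(4-hydroxyphenyl)-N-methoxy-N-methylacetamide
Conditions: MeNHOMe·HCl, EDC·HCl, HOBt, i-Pr2NEt, CH2Cl2/DMF, 0 °C → rt
Reagents that add atoms: N,O-dimethylhydroxylamine hydrochloride, CNOC.Cl
Why: Carbodiimide amidation to the Weinreb amide; the amine should outcompete the free phenol for the activated ester.

Step 9
Reactants: 17 2-(4-hydroxyphenyl)-N-methoxy-N-methylacetamide
Product: 18 N-methoxy-2-[4-(methoxymethoxy)phenyl]-N-methylacetamide
Conditions: MOMCl, i-Pr2NEt, CH2Cl2, 0 °C → rt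
Reagents that add atoms: chloromethyl methyl ether, COCCl
Why: Phenol O-alkylation; the MOM ether is inert to the aryllithium of step 10 and leaves together with the C5 MOM group in the last step.

Step 10
Reactants: 15 7-methoxy-5-(methoxymethoxy)-2,2-dimethyl-8-(3-methylbut-2-enyl)-2H-chromene; 18 N-methoxy-2-[4-(methoxymethoxy)phenyl]-N-methylacetamide
Product: 21 1-[7-methoxy-5-(methoxymethoxy)-2,2-dimethyl-8-(3-methylbut-2-enyl)-2H-chromen-6-yl]-2-[4-(methoxymethoxy)phenyl]ethanone, via aryllithium 19 (not isolated), via tetrahedral lithium adduct 20 (not isolated)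
Conditions: n-BuLi, THF, 0 °C, 1 h; 18, −78 → 0 °C; then H2O, 0 °C
Reagents that add atoms: none
Why: Directed ortho-metalation at C6, the only aromatic C–H and flanked by OMe and OMOM, then Weinreb ketone synthesis, in which the chelated tetrahedral adduct prevents over-addition.

Step 11
Reactants: 21 1-[7-methoxy-5-(methoxymethoxy)-2,2-dimethyl-8-(3-methylbut-2-enyl)-2H-chromen-6-yl]-2-[4-(methoxymethoxy)phenyl]ethanone
Product: 22 1-[5-hydroxy-7-methoxy-2,2-dimethyl-8-(3-methylbut-2-enyl)-2H-chromen-6-yl]-2-(4-hydroxyphenyl)ethanone (CNP0287261.0)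
Conditions: 3 M aq. HCl, MeOH, rt → 40 °C
Reagents that add atoms: none
Why: Acid-catalysed acetal methanolysis should remove both MOM ethers; no free hydroxyl lies ortho to the prenyl group, so acid-induced chroman formation is impossible, and the C5 phenol is held by a hydrogen bond to the ketone.

**Compound list**

1 | 5-methoxyresorcinol | COc1cc(O)cc(O)c1 | starting material
2 | 3-methoxy-5-(methoxymethoxy)phenol | COCOc1cc(O)cc(OC)c1 | intermediate
3 | 3-methoxy-5-(methoxymethoxy)phenyl N,N-diethylcarbamate | CCN(CC)C(=O)Oc1cc(OC)cc(OCOC)c1 | intermediate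
4 | [2-(diethylcarbamoyloxy)-4-methoxy-6-(methoxymethoxy)phenyl]lithium (lithium between carbamate and MOM ether) | CCN(CC)C(=O)Oc1cc(OC)cc(OCOC)c1[Li] | intermediate (not isolated)
5 | 5-methoxy-3-(methoxymethoxy)-2-(trimethylsilyl)phenyl N,N-diethylcarbamate | CCN(CC)C(=O)Oc1cc(OC)cc(OCOC)c1[Si](C)(C)C | intermediate
6 | prenyl bromide (1-bromo-3-methylbut-2-ene) | CC(C)=CCBr | starting material
7 | [2-(diethylcarbamoyloxy)-6-methoxy-4-(methoxymethoxy)-3-(trimethylsilyl)phenyl]lithium | CCN(CC)C(=O)Oc1c([Li])c(OC)cc(OCOC)c1[Si](C)(C)C | intermediate (not isolated)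
8 | 3-methoxy-5-(methoxymethoxy)-2-(3-methylbut-2-enyl)-6-(trimethylsilyl)phenyl N,N-diethylcarbamate | CCN(CC)C(=O)Oc1c(CC=C(C)C)c(OC)cc(OCOC)c1[Si](C)(C)C | intermediate
9 | 3-methoxy-5-(methoxymethoxy)-2-(3-methylbut-2-enyl)-6-(trimethylsilyl)phenol | COCOc1cc(OC)c(CC=C(C)C)c(O)c1[Si](C)(C)C | intermediate
10 | 3-methoxy-5-(methoxymethoxy)-2-(3-methylbut-2-enyl)-6-(trimethylsilyl)phenyl trifluoromethanesulfonate | COc1cc(OCOC)c([Si](C)(C)C)c(OS(=O)(=O)C(F)(F)F)c1CC=C(C)C | intermediate (key-step precursor)
11 | 3-methylbut-2-enal | CC(C)=CC=O | starting material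
12 | 5-methoxy-3-(methoxymethoxy)-6-(3-methylbut-2-enyl)-1,2-didehydrobenzene (aryne) | COC1=C(CC=C(C)C)C#CC(OCOC)=C1 | intermediate (not isolated)
13 | 5-methoxy-3-(methoxymethoxy)-6-(3-methylbut-2-enyl)-2-(2-methylprop-1-enyl)-2H-1-benzoxete (racemic) | COc1cc(OCOC)c2C(C=C(C)C)Oc2c1CC=C(C)C | intermediate (not isolated)
14 | (6Z)-3-methoxy-5-(methoxymethoxy)-2-(3-methylbut-2-enyl)-6-(3-methylbut-2-enylidene)cyclohexa-2,4-dien-1-one | CC(C)=C/C=C1/C(OCOC)=CC(OC)=C(CC=C(C)C)C1=O | intermediate (not isolated)
15 | 7-methoxy-5-(methoxymethoxy)-2,2-dimethyl-8-(3-methylbut-2-enyl)-2H-chromene | COc1cc(OCOC)c2C=CC(C)(C)Oc2c1CC=C(C)C | intermediate (key-step product)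
16 | 4-hydroxyphenylacetic acid | OC(=O)Cc1ccc(O)cc1 | starting material
17 | 2-(4-hydroxyphenyl)-N-methoxy-N-methylacetamide | CON(C)C(=O)Cc1ccc(O)cc1 | intermediate
18 | N-methoxy-2-[4-(methoxymethoxy)phenyl]-N-methylacetamide | CON(C)C(=O)Cc1ccc(OCOC)cc1 | intermediate
19 | [7-methoxy-5-(methoxymethoxy)-2,2-dimethyl-8-(3-methylbut-2-enyl)-2H-chromen-6-yl]lithium | [Li]c1c(OC)c(CC=C(C)C)c2OC(C)(C)C=Cc2c1OCOC | intermediate (not isolated)
20 | lithium 1-[methoxy(methyl)amino]-1-[7-methoxy-5-(methoxymethoxy)-2,2-dimethyl-8-(3-methylbut-2-enyl)-2H-chromen-6-yl]-2-[4-(methoxymethoxy)phenyl]ethanolate (tetrahedral adduct, racemic) | COCOc1ccc(CC(O[Li])(N(C)OC)c2c(OC)c(CC=C(C)C)c3OC(C)(C)C=Cc3c2OCOC)cc1 | intermediate (not isolated)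
21 | 1-[7-methoxy-5-(methoxymethoxy)-2,2-dimethyl-8-(3-methylbut-2-enyl)-2H-chromen-6-yl]-2-[4-(methoxymethoxy)phenyl]ethanone | COCOc1ccc(CC(=O)c2c(OC)c(CC=C(C)C)c3OC(C)(C)C=Cc3c2OCOC)cc1 | intermediate
22 | 1-[5-hydroxy-7-methoxy-2,2-dimethyl-8-(3-methylbut-2-enyl)-2H-chromen-6-yl]-2-(4-hydroxyphenyl)ethanone (CNP0287261.0) | COc1c(CC=C(C)C)c2c(c(O)c1C(=O)Cc1ccc(O)cc1)C=CC(C)(C)O2 | target

**Step count**

Total steps: 11. Longest linear sequence: 9 (steps 1–7, 10, 11); steps 8 and 9 form the side branch.

**Steps most likely to fail**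

Step 7. The aldehyde oxygen may add at the wrong aryne terminus, or the aryne may be diverted into ene reaction with prenyl groups or into capture of the quinone methide by a second aryne. Fallback without an aryne, setting out from phenol 9: fluoride-promoted protodesilylation (TBAF·3H2O, THF, 50 °C) removes the trimethylsilyl group and gives 3-methoxy-5-(methoxymethoxy)-2-(3-methylbut-2-enyl)phenol F1. Amine-salt-catalysed condensation of this phenol with 3-methylbut-2-enal 11 (ethylenediammonium diacetate, toluene, reflux) attacks the only free ortho carbon, dehydrates to the same quinone methide 14 and closes by the same oxa-6π step. It comes back to the route at chromene 15.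

Step 10. Proton transfer from the benzylic CH2 of amide 18 to the hindered aryllithium may outrun addition and return the chromene. Fallback that forms the CH2–aryl bond instead, setting out from chromene 15: aryllithium 19 is generated as before and quenched with N-methoxy-N-methylacetamide. This passes through the lithium hemiaminal adduct F2 and gives, on aqueous work-up, 1-[7-methoxy-5-(methoxymethoxy)-2,2-dimethyl-8-(3-methylbut-2-enyl)-2H-chromen-6-yl]ethanone F3. Palladium-catalysed α-arylation of this methyl ketone with 1-bromo-4-(methoxymethoxy)benzene (Pd2(dba)3, Xantphos, NaOt-Bu, toluene, 80 °C) comes back to the route at ketone 21.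

Step 3. Metalation on the methoxy side of the carbamate may compete with metalation on the MOM side, giving a mixture of silyl regioisomers. Fallback that makes the silylation site unique by symmetry, setting out from 5-methoxyresorcinol 1: double carbamoylation (Et2NCOCl, K2CO3, MeCN, 80 °C) gives 5-methoxy-1,3-phenylene bis(N,N-diethylcarbamate) F4. s-BuLi/TMEDA at −78 °C metalates the single position between the two carbamates to give the 2-lithio bis-carbamate F5, and TMSCl gives 5-methoxy-2-(trimethylsilyl)-1,3-phenylene bis(N,N-diethylcarbamate) F6. Controlled reductive removal of one carbamate (LiAlH4, THF, 0 °C; the aluminium phenoxide formed deactivates the second carbamate) gives 3-hydroxy-5-methoxy-2-(trimethylsilyl)phenyl N,N-diethylcarbamate F7. MOMCl/i-Pr2NEt then comes back to the route at silyl carbamate 5.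

**Further compounds**

F1 | step 7 | 3-methoxy-5-(methoxymethoxy)-2-(3-methylbut-2-enyl)phenol | COCOc1cc(O)c(CC=C(C)C)c(OC)c1
F2 | step 10 | lithium hemiaminal adduct of 19 with N-methoxy-N-methylacetamide: lithium 1-[methoxy(methyl)amino]-1-[7-methoxy-5-(methoxymethoxy)-2,2-dimethyl-8-(3-methylbut-2-enyl)-2H-chromen-6-yl]ethanolate (racemic) | CC(O[Li])(N(C)OC)c1c(OC)c(CC=C(C)C)c2OC(C)(C)C=Cc2c1OCOC
F3 | step 10 | 1-[7-methoxy-5-(methoxymethoxy)-2,2-dimethyl-8-(3-methylbut-2-enyl)-2H-chromen-6-yl]ethanone | CC(=O)c1c(OC)c(CC=C(C)C)c2OC(C)(C)C=Cc2c1OCOC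
F4 | step 3 | 5-methoxy-1,3-phenylene bis(N,N-diethylcarbamate) | CCN(CC)C(=O)Oc1cc(OC)cc(OC(=O)N(CC)CC)c1
F5 | step 3 | 2-lithio bis-carbamate: [2,6-bis(diethylcarbamoyloxy)-4-methoxyphenyl]lithium | CCN(CC)C(=O)Oc1cc(OC)cc(OC(=O)N(CC)CC)c1[Li]
F6 | step 3 | 5-methoxy-2-(trimethylsilyl)-1,3-phenylene bis(N,N-diethylcarbamate) | CCN(CC)C(=O)Oc1cc(OC)cc(OC(=O)N(CC)CC)c1[Si](C)(C)C
F7 | step 3 | 3-hydroxy-5-methoxy-2-(trimethylsilyl)phenyl N,N-diethylcarbamate | CCN(CC)C(=O)Oc1cc(OC)cc(O)c1[Si](C)(C)C
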